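**Plan**

- Numbering is that of the eudesmanes: ring A = C1–C5 and C10, ring B = C5–C10, C14 on C10, C15 on C4, C11(=C13)–C12 on C7. The retrosynthesis cuts the C9 ester, then the acrylic acid back to a C7–CH2–CHO arm, then C8–C9 and C6–C7 of ring B together, then the four-membered ring C9–C10–C5–C6.
- Enabling feature: the oxygen-bearing C9 and the methylene C6 sit on the adjacent fusion atoms C10 and C5 of ring A. A C9 ketone can therefore be tied to C6 as a strained cyclobutanone fused to ring A, which is an enone–alkene [2+2] adduct. Inserting a two-carbon alkyne unit (C8, C7) into its C9–C6 bond turns the bicyclo[4.2.0]octane into the decalin.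
- Forward order: ring A (3-methylcyclohexenone) → four-membered ring → ring B by two-carbon ring expansion → C4 carbinol, C9 alcohol and C7 hydrogenation → ester → acrylic acid.
- Stereochemistry: C10 from the enantioselective photocycloaddition; C5 by base equilibration next to the C4 ketone (trans-decalin); C4 by α-face epoxidation opposite the axial C14 methyl, then hydride opening; C9 by axial hydride delivery; C7 by hydrogenation directed by the C9 hydroxyl; the side-chain centre from (3S)-3-methylpentanoic acid.

Key step: step 4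

**Step 1**
Reactants: 1 3-methylcyclohex-2-en-1-one; 2 vinyl acetate
Product: 3 (6S)-6-methyl-2-oxobicyclo[4.2.0]octan-7-yl acetate (head-to-tail adduct, epimer mixture at C1 and C7)
Conditions: oxazaborolidine from α,α-diphenylprolinol and 2,4,6-trifluorophenylboronic acid (enantiomer chosen to give 6S), activated with AlBr3 (0.5 equiv), 2 (10 equiv), CH2Cl2, hν (366 nm), −75 °C
Reagents that add atoms: none
Why: In this chiral-Lewis-acid-catalysed enone–alkene [2+2] photocycloaddition only the Lewis-acid-bound enone should absorb at 366 nm, the catalyst should shield one enone face and so set the quaternary C10, and the electron-rich alkene should add head-to-tail so that the acetoxy carbon (C9) bonds to the methyl-bearing β-carbon.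

**Step 2**
Reactants: 3 (6S)-6-methyl-2-oxobicyclo[4.2.0]octan-7-yl acetate
Product: 4 (1S,6S)-7-hydroxy-6-methylbicyclo[4.2.0]octan-2-one (cis-fused, C7 epimers)
Conditions: K2CO3 (0.2 equiv), MeOH, rt
Reagents that add atoms: none
Why: Base-catalysed methanolysis of the acetate should free the cyclobutanol while the same medium epimerises C1 (α to the ketone) to the stable cis-fused bicyclo[4.2.0]octanone; the quaternary centre is untouched.

**Step 3**
Reactants: 4 (1S,6S)-7-hydroxy-6-methylbicyclo[4.2.0]octan-2-one
Product: 5 (1S,6S)-6-methylbicyclo[4.2.0]octane-2,7-dione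
Conditions: Dess–Martin periodinane (1.3 equiv), CH2Cl2, rt
Reagents that add atoms: none
Why: Dess–Martin oxidation of the secondary cyclobutanol should converge both C7 epimers to the cyclobutanone under neutral conditions that leave the ring fusion alone.

**Step 4**
Reactants: 5 (1S,6S)-6-methylbicyclo[4.2.0]octane-2,7-dione; 6 4,4-diethoxybut-1-yne
Product: 7 (4aS,8aS)-7-(2,2-diethoxyethyl)-4a-methyl-3,4,4a,8a-tetrahydronaphthalene-1,5(2H,8H)-dione (cis-fused)
Conditions: Ni(cod)2 (10 mol %), PCy3 (20 mol %), toluene, 100 °C, 6 (1.5 equiv) added over 6 h by syringe pump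
Reagents that add atoms: none
Why: Zerovalent nickel should couple the strained C9 ketone and the alkyne oxidatively to an oxanickelacyclopentene (C9–C8 bond), β-carbon elimination should then break the C9–C6 bond of the four-membered ring to give a seven-membered nickelacycle, and C(sp3)–C(sp2) reductive elimination should join C6 to C7, so that both bonds arise in one catalytic cycle. The closest known reaction type is the nickel-catalysed intermolecular insertion of alkynes into cyclobutanones to give cyclohex-2-enones. Ring B is closed not by an exo or endo cyclisation but by two-atom ring expansion of the cyclobutanone, the closing event being reductive elimination from the nickelacycloheptenone. No stereocentre is created: C10 and C5 are not touched and keep the configuration of 5, and C7 and C8 leave as the enone double bond. Three selectivities are needed: the cyclobutanone carbonyl should react rather than the unstrained C4 ketone because only its ring opening releases strain; the C9–C6 bond should be cut rather than C9–C10 because β-carbon elimination places nickel on the CH2 carbon and not on the quaternary C10; and the CH terminus of the alkyne should bond to the hindered C9 while the substituted carbon stays on nickel and becomes C7. Slow addition of the 1-alkyne is meant to keep its nickel-mediated oligomerisation slower than the coupling.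

**Step 5**
Reactants: 7 (4aS,8aS)-7-(2,2-diethoxyethyl)-4a-methyl-3,4,4a,8a-tetrahydronaphthalene-1,5(2H,8H)-dione
Product: 9 (4aS,8aS)-3-(2,2-diethoxyethyl)-8a-methyl-5-methylidene-4a,5,6,7,8,8a-hexahydronaphthalen-1(4H)-one, via trans-dione 8 (not isolated)
Conditions: Ph3PCH3Br (2.0 equiv), KOtBu (2.3 equiv), THF, 0 °C to rt
Reagents that add atoms: methyltriphenylphosphonium bromide, C[P+](c1ccccc1)(c1ccccc1)c1ccccc1.[Br-]
Why: The basic ylide medium should first equilibrate C5 (α to the C4 ketone) to the trans-fused dione 8, favoured as in 4-oxo-5α-steroids because the carbonyl removes a 1,3-diaxial contact of the angular methyl, and Wittig methylenation should then take place at the saturated C4 ketone rather than at the conjugated C9 carbonyl shielded by the quaternary C10.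

**Step 6**
Reactants: 9 (4aS,8aS)-3-(2,2-diethoxyethyl)-8a-methyl-5-methylidene-4a,5,6,7,8,8a-hexahydronaphthalen-1(4H)-one
Product: 10 the 4α,15-epoxide of 9 (spiro-oxirane at C4, oxygen on the face opposite the C14 methyl, CH2 on the same face as it)
Conditions: mCPBA (1.1 equiv), CH2Cl2, 0 °C
Reagents that add atoms: 3-chloroperoxybenzoic acid, O=C(OO)c1cccc(Cl)c1
Why: In this Prilezhaev epoxidation the electron-rich 1,1-disubstituted alkene should react while the enone double bond does not, and the peracid should approach equatorially from the α face because the axial β trajectory is blocked by the 1,3-diaxial C14 methyl, which places the C4 oxygen α.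

**Step 7**
Reactants: 10 the 4α,15-epoxide of 9
Product: 11 (1S,4aR,5R,8aS)-3-(2,2-diethoxyethyl)-5,8a-dimethyl-1,4,4a,5,6,7,8,8a-octahydronaphthalene-1,5-diol
Conditions: LiAlH4 (2 equiv), Et2O, −20 °C to rt
Reagents that add atoms: none
Why: Hydride should open the epoxide at its CH2 carbon to leave the C4 tertiary alcohol with oxygen α and methyl β, and 1,2-reduction of the enone by axial attack anti to the neighbouring axial C14 methyl should give the equatorial 9β-alcohol.

**Step 8**
Reactants: 11 (1S,4aR,5R,8aS)-3-(2,2-diethoxyethyl)-5,8a-dimethyl-1,4,4a,5,6,7,8,8a-octahydronaphthalene-1,5-diol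
Product: 12 (1S,3R,4aR,5R,8aS)-3-(2,2-diethoxyethyl)-5,8a-dimethyldecahydronaphthalene-1,5-diol
Conditions: [Ir(cod)(PCy3)(py)]PF6 (5 mol %), H2 (1 atm), CH2Cl2, 0 °C to rt
Reagents that add atoms: none
Why: In this hydroxyl-directed homogeneous hydrogenation the cationic iridium should bind the allylic 9β-hydroxyl and deliver both hydrogens to the β face of C7=C8, so that H7 is β and the side chain is α (axial), the epimer that an undirected α-face hydrogenation would not give.

**Step 9**
Reactants: 12 (1S,3R,4aR,5R,8aS)-3-(2,2-diethoxyethyl)-5,8a-dimethyldecahydronaphthalene-1,5-diol; 13 (3S)-3-methylpentanoic acid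
Product: 14 (1S,3R,4aR,5R,8aS)-3-(2,2-diethoxyethyl)-5-hydroxy-5,8a-dimethyldecahydronaphthalen-1-yl (3S)-3-methylpentanoate
Conditions: DCC (1.5 equiv), DMAP (0.3 equiv), CH2Cl2, rt
Reagents that add atoms: none
Why: Steglich esterification should acylate the secondary C9 hydroxyl and leave the tertiary C4 hydroxyl alone, and the stereocentre of the acid is β to the carbonyl and cannot epimerise.

**Step 10**
Reactants: 14 (1S,3R,4aR,5R,8aS)-3-(2,2-diethoxyethyl)-5-hydroxy-5,8a-dimethyldecahydronaphthalen-1-yl (3S)-3-methylpentanoate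
Product: 15 (1S,3R,4aR,5R,8aS)-5-hydroxy-5,8a-dimethyl-3-(2-oxoethyl)decahydronaphthalen-1-yl (3S)-3-methylpentanoate
Conditions: AcOH/THF/H2O (3:1:1), 40 °C
Reagents that add atoms: water, O
Why: Mild acid-catalysed acetal hydrolysis should unveil the aldehyde without touching the ester or dehydrating the tertiary alcohol.

**Step 11**
Reactants: 15 (1S,3R,4aR,5R,8aS)-5-hydroxy-5,8a-dimethyl-3-(2-oxoethyl)decahydronaphthalen-1-yl (3S)-3-methylpentanoate
Product: 16 (1S,3R,4aR,5R,8aS)-5-hydroxy-5,8a-dimethyl-3-(3-oxoprop-1-en-2-yl)decahydronaphthalen-1-yl (3S)-3-methylpentanoate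
Conditions: 37% aq. CH2O (1.5 equiv), pyrrolidine (10 mol %), propionic acid (10 mol %), i-PrOH, 45 °C
Reagents that add atoms: formaldehyde, C=O
Why: Amine-catalysed α-methylenation (Mannich condensation then elimination) should place C13 on C11 through the enamine of the aldehyde, which does not involve the C7 stereocentre.

**Step 12**
Reactants: 16 (1S,3R,4aR,5R,8aS)-5-hydroxy-5,8a-dimethyl-3-(3-oxoprop-1-en-2-yl)decahydronaphthalen-1-yl (3S)-3-methylpentanoate
Product: 17 2-[(2R,4S,4aS,8R,8aR)-8-hydroxy-4a,8-dimethyl-4-{[(3S)-3-methylpentanoyl]oxy}decahydronaphthalen-2-yl]prop-2-enoic acid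
Conditions: NaClO2 (3 equiv), NaH2PO4 (3 equiv), 2-methylbut-2-ene (10 equiv), t-BuOH/H2O, 0 °C to rt
Reagents that add atoms: sodium chlorite, [Na+].[O-]Cl=O
Why: Pinnick oxidation should convert the 2-substituted acrolein to the acrylic acid without affecting the ester, the alkene or any stereocentre.

**Compound list**

1 | 3-methylcyclohex-2-en-1-one | CC1=CC(=O)CCC1 | starting material
2 | vinyl acetate | C=COC(C)=O | starting material
3 | (6S)-6-methyl-2-oxobicyclo[4.2.0]octan-7-yl acetate (epimer mixture at C1 and C7) | CC(=O)OC1CC2[C@]1(C)CCCC2=O | intermediate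
4 | (1S,6S)-7-hydroxy-6-methylbicyclo[4.2.0]octan-2-one (cis-fused, C7 epimers) | OC1C[C@H]2[C@]1(C)CCCC2=O | intermediate
5 | (1S,6S)-6-methylbicyclo[4.2.0]octane-2,7-dione | O=C1C[C@H]2[C@]1(C)CCCC2=O | intermediate
6 | 4,4-diethoxybut-1-yne | C#CCC(OCC)OCC | starting material
7 | (4aS,8aS)-7-(2,2-diethoxyethyl)-4a-methyl-3,4,4a,8a-tetrahydronaphthalene-1,5(2H,8H)-dione (cis-fused) | CCOC(OCC)CC1=CC(=O)[C@@]2(C)CCCC(=O)[C@H]2C1 | intermediate
8 | (4aS,8aR)-7-(2,2-diethoxyethyl)-4a-methyl-3,4,4a,8a-tetrahydronaphthalene-1,5(2H,8H)-dione (trans-fused) | CCOC(OCC)CC1=CC(=O)[C@@]2(C)CCCC(=O)[C@@H]2C1 | intermediate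
9 | (4aS,8aS)-3-(2,2-diethoxyethyl)-8a-methyl-5-methylidene-4a,5,6,7,8,8a-hexahydronaphthalen-1(4H)-one (trans-fused) | CCOC(OCC)CC1=CC(=O)[C@@]2(C)CCCC(=C)[C@@H]2C1 | intermediate
10 | 4α,15-epoxide of 9 (spiro-oxirane at C4, oxygen anti to the C14 methyl) | CCOC(OCC)CC1=CC(=O)[C@@]2(C)CCC[C@]3(CO3)[C@@H]2C1 | intermediate
11 | (1S,4aR,5R,8aS)-3-(2,2-diethoxyethyl)-5,8a-dimethyl-1,4,4a,5,6,7,8,8a-octahydronaphthalene-1,5-diol | CCOC(OCC)CC1=C[C@H](O)[C@@]2(C)CCC[C@@](C)(O)[C@@H]2C1 | intermediate
12 | (1S,3R,4aR,5R,8aS)-3-(2,2-diethoxyethyl)-5,8a-dimethyldecahydronaphthalene-1,5-diol | CCOC(OCC)C[C@H]1C[C@H](O)[C@@]2(C)CCC[C@@](C)(O)[C@@H]2C1 | intermediate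
13 | (3S)-3-methylpentanoic acid | CC[C@H](C)CC(=O)O | starting material
14 | (1S,3R,4aR,5R,8aS)-3-(2,2-diethoxyethyl)-5-hydroxy-5,8a-dimethyldecahydronaphthalen-1-yl (3S)-3-methylpentanoate | CCOC(OCC)C[C@H]1C[C@H](OC(=O)C[C@@H](C)CC)[C@@]2(C)CCC[C@@](C)(O)[C@@H]2C1 | intermediate
15 | (1S,3R,4aR,5R,8aS)-5-hydroxy-5,8a-dimethyl-3-(2-oxoethyl)decahydronaphthalen-1-yl (3S)-3-methylpentanoate | O=CC[C@H]1C[C@H](OC(=O)C[C@@H](C)CC)[C@@]2(C)CCC[C@@](C)(O)[C@@H]2C1 | intermediate
16 | (1S,3R,4aR,5R,8aS)-5-hydroxy-5,8a-dimethyl-3-(3-oxoprop-1-en-2-yl)decahydronaphthalen-1-yl (3S)-3-methylpentanoate | C=C(C=O)[C@H]1C[C@H](OC(=O)C[C@@H](C)CC)[C@@]2(C)CCC[C@@](C)(O)[C@@H]2C1 | intermediate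
17 | 2-[(2R,4S,4aS,8R,8aR)-8-hydroxy-4a,8-dimethyl-4-{[(3S)-3-methylpentanoyl]oxy}decahydronaphthalen-2-yl]prop-2-enoic acid | C=C(C(=O)O)[C@H]1C[C@H](OC(=O)C[C@@H](C)CC)[C@@]2(C)CCC[C@@](C)(O)[C@@H]2C1 | target

**Step count and risks**

Total steps: 12. Longest linear sequence: 12 steps (1 → 17).

Steps most likely to fail:

1. Step 4 (ring expansion). The 1-alkyne may oligomerise at zerovalent nickel faster than it couples with the α-quaternary cyclobutanone, or β-carbon elimination may go toward C10 instead of C6. The fallback sets out from 5 and comes back at 7, without nickel. Ethynylmagnesium bromide with CeCl3 at −78 °C would add to the strained four-ring carbonyl of 5 to give the carbinol (1S,6S)-7-ethynyl-7-hydroxy-6-methylbicyclo[4.2.0]octan-2-one F1. Allenation of its terminal alkyne with 2,2-diethoxyacetaldehyde (ZnI2, morpholine, toluene, heat) would give the allenyl cyclobutanol (1S,6S)-7-(4,4-diethoxybuta-1,2-dien-1-yl)-7-hydroxy-6-methylbicyclo[4.2.0]octan-2-one F2. Catalytic [Rh(OH)(cod)]2 with a bisphosphine in toluene would then expand the ring: β-carbon elimination of the rhodium cyclobutanolate toward the CH2 carbon, 1,4-addition of the alkylrhodium to the allenyl ketone and protonation would return enedione 7.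

2. Step 1 (enantioselective photocycloaddition). Binding of the ester carbonyl of vinyl acetate to the Lewis acid, or background excitation of free enone, may erode facial control, and some head-to-head adduct may form. The fallback sets out from 1 and comes back at 5. Enone 1 would be irradiated without catalyst in the presence of the C2-symmetric ketene acetal (4R,5R)-4,5-dimethyl-2-methylidene-1,3-dioxolane. The two facial adducts are then diastereomers; after equilibration to the cis ring fusion on basic alumina they would be separated by chromatography to give (1S,4'R,5'R,6S)-4',5',6-trimethylspiro[bicyclo[4.2.0]octane-7,2'-[1,3]dioxolan]-2-one F3. Aqueous oxalic acid in THF would hydrolyse the ketal to dione 5.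

3. Step 5 (epimerisation and methylenation). The ylide may methylenate the cis isomer before C5 has equilibrated, attack the C9 carbonyl, or be consumed in dienolate formation from the enone. The fallback sets out from 7 and comes back at 9. DBU in toluene would equilibrate 7 to the trans-dione 8, which is isolated. (Trimethylsilyl)methyllithium with CeCl3 in THF at −78 °C, a non-basic nucleophile, would add to the saturated C4 ketone to give the β-hydroxysilane (4aR,8aS)-3-(2,2-diethoxyethyl)-5-hydroxy-8a-methyl-5-[(trimethylsilyl)methyl]-4a,5,6,7,8,8a-hexahydronaphthalen-1(4H)-one F4 (C5 epimers). KH in THF would then effect Peterson elimination to 9.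

**Further compounds**

F1 | step 4 | (1S,6S)-7-ethynyl-7-hydroxy-6-methylbicyclo[4.2.0]octan-2-one (C7 epimers) | C#CC1(O)C[C@H]2[C@]1(C)CCCC2=O
F2 | step 4 | (1S,6S)-7-(4,4-diethoxybuta-1,2-dien-1-yl)-7-hydroxy-6-methylbicyclo[4.2.0]octan-2-one | CCOC(OCC)C=C=CC1(O)C[C@H]2[C@]1(C)CCCC2=O
F3 | step 1 | (1S,4'R,5'R,6S)-4',5',6-trimethylspiro[bicyclo[4.2.0]octane-7,2'-[1,3]dioxolan]-2-one | C[C@H]1OC2(C[C@H]3[C@]2(C)CCCC3=O)O[C@@H]1C
F4 | step 5 | (4aR,8aS)-3-(2,2-diethoxyethyl)-5-hydroxy-8a-methyl-5-[(trimethylsilyl)methyl]-4a,5,6,7,8,8a-hexahydronaphthalen-1(4H)-one (C5 epimers) | CCOC(OCC)CC1=CC(=O)[C@@]2(C)CCCC(O)(C[Si](C)(C)C)[C@@H]2C1
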